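**Retrosynthetic overview**
1. Target 18 ⇐ 17 by one acidolysis (tert-butyl ester and three catechol acetonides); 17 ⇐ alcohol 15 + succinic anhydride on the only free hydroxyl (O4).
2. 15 ⇐ ketone 14 by substrate-controlled hydride reduction; in 14 (trans-3,5-diester, C4 sp2) C1 is not yet a stereocentre, so this step fixes C4 and C1 together.
3. Key step (step 6): both secondary caffeate C–O bonds (C3–O, C5–O) ⇐ achiral ketone 10 + caffeic perester 12 by a radical copper/chiral-enamine α-acyloxylation that sets 3R,5R without acylating any alcohol.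
4. 10 ⇐ Diels–Alder of 2-silyloxybutadiene 8 with the pyruvate enol caffeate 7, so the quaternary C1 is built with its tertiary ester already on oxygen.
5. Ring order: the three arene rings are bought (catechol acetonide, extended by Heck reaction with acrylic acid); the cyclohexane is the only ring made, by the [4+2] of step 4.

Shorthand: Caf* = (E)-3-(2,2-dimethyl-1,3-benzodioxol-5-yl)prop-2-enoyl (caffeoyl with its catechol as the acetonide). Ring numbering follows quinic acid (C1 quaternary, C4 between C3 and C5).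

The cinchona amine pseudo-enantiomer meant is the one that gives the (R) sense at each α-carbon in step 6; the sense is checked on the first mono-ester.

Step 1
Reactants: 1 2,2-dimethyl-1,3-benzodioxole
Product: 2 5-bromo-2,2-dimethyl-1,3-benzodioxole
Conditions: NBS (1.05 equiv), MeCN, 0 °C to rt
Reagents that add atoms: N-bromosuccinimide, O=C1CCC(=O)N1Br
Why: Electrophilic aromatic bromination goes para to a ring oxygen, the only activated unhindered position, and no stereocentre is formed.

Step 2
Reactants: 2 5-bromo-2,2-dimethyl-1,3-benzodioxole; 3 acrylic acid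
Product: 4 (E)-3-(2,2-dimethyl-1,3-benzodioxol-5-yl)prop-2-enoic acid (Caf*-OH)
Conditions: Pd(OAc)2 (2 mol%), P(o-tol)3 (4 mol%), NaOAc, DMF, 110 °C; aq. citric acid work-up
Reagents that add atoms: none
Why: Heck reaction; syn insertion followed by syn β-hydride elimination gives the E alkene only.

Step 3
Reactants: 4 Caf*-OH; 5 tert-butyl pyruvate
Product: 7 tert-butyl 2-(Caf*-oxy)prop-2-enoate, via acid chloride 6 (not isolated)
Conditions: (COCl)2, DMF (cat.), CH2Cl2, 0 °C to rt, evaporate; then 5, Et3N, DMAP (cat.), CH2Cl2, −20 °C to rt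
Reagents that add atoms: none
Why: O-acylation of the pyruvate enolate by the acid chloride (enol ester formation) gives the captodative 2-acyloxyacrylate, and no stereocentre is formed.

Step 4
Reactants: 7 tert-butyl 2-(Caf*-oxy)prop-2-enoate; 8 2-(trimethylsilyloxy)buta-1,3-diene
Product: 10 tert-butyl 1-(Caf*-oxy)-4-oxocyclohexane-1-carboxylate, via silyl enol ether cycloadduct 9 (not isolated)
Conditions: 8 (2 equiv), BHT (cat.), toluene, 110 °C, sealed tube; then 1 M HCl, THF, 0 °C
Reagents that add atoms: none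
Why: Diels–Alder cycloaddition with "para" regiochemistry between the 2-silyloxy diene and the 1,1-disubstituted acrylate (more reactive than the β-aryl cinnamate alkene), then enol ether hydrolysis, gives an achiral ketone whose C1 carries two identical ring arms.

Step 5
Reactants: 4 Caf*-OH
Product: 12 tert-butyl (E)-3-(2,2-dimethyl-1,3-benzodioxol-5-yl)prop-2-eneperoxoate (Caf*-OO-t-Bu), via acyl imidazolide 11 (not isolated)
Conditions: 1,1'-carbonyldiimidazole (1.1 equiv), THF, rt, 1 h (until CO2 evolution stops); then t-BuOOH (5.5 M in decane, 1.5 equiv), 0 °C to rt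
Reagents that add atoms: tert-butyl hydroperoxide, CC(C)(C)OO
Why: The acid is activated as its acyl imidazolide with loss of CO2, and nucleophilic acyl substitution by the hydroperoxide then gives the perester (imidazolide perester synthesis) under neutral conditions with no stereocentre involved.

Step 6
Reactants: 10 tert-butyl 1-(Caf*-oxy)-4-oxocyclohexane-1-carboxylate; 12 Caf*-OO-t-Bu
Product: 14 tert-butyl (3R,5R)-1,3,5-tris(Caf*-oxy)-4-oxocyclohexane-1-carboxylate, via mono-ester ketone 13 (not isolated)
Conditions: 12 (2.6 equiv), 9-amino-9-deoxy-epi-quinidine or 9-amino-9-deoxy-epi-quinine (20 mol%; the pseudo-enantiomer that gives the (3R,5R)-ketone), Cl3CCO2H (40 mol%), Cu(MeCN)4PF6 (10 mol%), MeCN/THF, 0 °C to rt, argon, dark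
Reagents that add atoms: none
Why: Proposed new method: an enamine-mediated Kharasch–Sosnovsky-type radical α-acyloxylation in which Cu(MeCN)4PF6 (monovalent copper) cleaves the O–O bond of 12 to a tert-butoxyl radical and a divalent copper Caf* carboxylate, tert-butoxyl turns the secondary enamine of the ketone into an α-imino carbon radical (N–H abstraction or one-electron oxidation, as in SOMO-type enamine catalysis), the radical is captured by the divalent copper carboxylate and the C–O bond forms by reductive elimination from trivalent copper on the enamine face left open by the cinchona scaffold, hydrolysis frees the amine, and the sequence repeats at the other α-carbon under catalyst control to give the trans (3R,5R) diester (the C1 epimers of 13 converge because C1 is not a stereocentre in 14); the closest known reactions are the Kharasch–Sosnovsky allylic acyloxylation with peresters, the SOMO-type α-chlorination of enamines with copper salts, and the polar primary-amine-catalysed α-benzoyloxylation of cyclic ketones with dibenzoyl peroxide.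

Step 7
Reactants: 14 tert-butyl (3R,5R)-1,3,5-tris(Caf*-oxy)-4-oxocyclohexane-1-carboxylate
Product: 15 tert-butyl 1,3,5-tri-O-Caf*-(−)-quinate (4-OH cis to the 1- and 3-acyloxy groups, trans to the 5-acyloxy group)
Conditions: NaBH4 (1 equiv), CeCl3·7H2O (1 equiv), THF/MeOH 4:1, −78 °C, 30 min; AcOH quench at −78 °C
Reagents that add atoms: none
Why: Luche-type hydride reduction in which the quinate-type chair (tert-butyl ester equatorial, 1- and 3-acyloxy groups axial) takes hydride axially and anti to the axial C3–O bond (Felkin–Anh polar control), giving the equatorial 4-OH cis to O3 and O1 and so setting C4 and C1 together, while the cold acidic quench suppresses acyl migration.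

Step 8
Reactants: 15 tert-butyl 1,3,5-tri-O-Caf*-(−)-quinate; 16 succinic anhydride
Product: 17 tert-butyl 1,3,5-tri-O-Caf*-4-O-(3-carboxypropanoyl)-(−)-quinate
Conditions: 16 (3 equiv), DMAP (0.2 equiv), pyridine, CH2Cl2, 0 °C to rt
Reagents that add atoms: none
Why: DMAP-catalysed ring-opening acylation of the only free hydroxyl by the cyclic anhydride gives the hemisuccinate without touching a stereocentre.

Step 9
Reactants: 17 tert-butyl 1,3,5-tri-O-Caf*-4-O-(3-carboxypropanoyl)-(−)-quinate
Product: 18 1,3,5-tri-O-caffeoyl-4-O-succinoyl-(−)-quinic acid (target)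
Conditions: TFA/H2O 9:1, 0 °C to rt, 3 h; evaporate; reversed-phase HPLC
Reagents that add atoms: none
Why: Acidolysis removes the tert-butyl ester (E1 loss of 2-methylpropene) and hydrolyses the three catechol isopropylidene ketals, while the cinnamate and succinate esters survive and the absence of base prevents acyl migration or epimerisation.

**Compound list**
1 | 2,2-dimethyl-1,3-benzodioxole (catechol acetonide) | CC1(C)Oc2ccccc2O1 | starting material
2 | 5-bromo-2,2-dimethyl-1,3-benzodioxole | CC1(C)Oc2ccc(Br)cc2O1 | intermediate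
3 | acrylic acid | C=CC(=O)O | starting material
4 | (E)-3-(2,2-dimethyl-1,3-benzodioxol-5-yl)prop-2-enoic acid (Caf*-OH) | OC(=O)/C=C/c1ccc2OC(C)(C)Oc2c1 | intermediate
5 | tert-butyl pyruvate | CC(=O)C(=O)OC(C)(C)C | starting material
6 | (E)-3-(2,2-dimethyl-1,3-benzodioxol-5-yl)prop-2-enoyl chloride (Caf*-Cl) | ClC(=O)/C=C/c1ccc2OC(C)(C)Oc2c1 | intermediate (not isolated)
7 | tert-butyl 2-(Caf*-oxy)prop-2-enoate | C=C(OC(=O)/C=C/c1ccc2OC(C)(C)Oc2c1)C(=O)OC(C)(C)C | intermediate
8 | 2-(trimethylsilyloxy)buta-1,3-diene | C=CC(=C)O[Si](C)(C)C | starting material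
9 | racemic tert-butyl 1-(Caf*-oxy)-4-(trimethylsilyloxy)cyclohex-3-ene-1-carboxylate | C[Si](C)(C)OC1=CCC(OC(=O)/C=C/c2ccc3OC(C)(C)Oc3c2)(C(=O)OC(C)(C)C)CC1 | intermediate (not isolated)
10 | tert-butyl 1-(Caf*-oxy)-4-oxocyclohexane-1-carboxylate (achiral) | O=C1CCC(OC(=O)/C=C/c2ccc3OC(C)(C)Oc3c2)(C(=O)OC(C)(C)C)CC1 | intermediate
11 | (E)-3-(2,2-dimethyl-1,3-benzodioxol-5-yl)-1-(1H-imidazol-1-yl)prop-2-en-1-one (Caf*-imidazolide) | O=C(/C=C/c1ccc2OC(C)(C)Oc2c1)n1ccnc1 | intermediate (not isolated)
12 | tert-butyl (E)-3-(2,2-dimethyl-1,3-benzodioxol-5-yl)prop-2-eneperoxoate (Caf*-OO-t-Bu) | CC(C)(C)OOC(=O)/C=C/c1ccc2OC(C)(C)Oc2c1 | intermediate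
13 | tert-butyl (3R)-1,3-bis(Caf*-oxy)-4-oxocyclohexane-1-carboxylate (both C1 epimers) | O=C1CCC(OC(=O)/C=C/c2ccc3OC(C)(C)Oc3c2)(C(=O)OC(C)(C)C)C[C@H]1OC(=O)/C=C/c1ccc2OC(C)(C)Oc2c1 | intermediate (not isolated)
14 | tert-butyl (3R,5R)-1,3,5-tris(Caf*-oxy)-4-oxocyclohexane-1-carboxylate (trans-3,5; C1 not a stereocentre) | O=C1[C@H](OC(=O)/C=C/c2ccc3OC(C)(C)Oc3c2)CC(OC(=O)/C=C/c2ccc3OC(C)(C)Oc3c2)(C(=O)OC(C)(C)C)C[C@H]1OC(=O)/C=C/c1ccc2OC(C)(C)Oc2c1 | intermediate
15 | tert-butyl 1,3,5-tri-O-Caf*-(−)-quinate (3R,5R; 4-OH cis to O1 and O3, trans to O5) | O[C@H]1[C@H](OC(=O)/C=C/c2ccc3OC(C)(C)Oc3c2)C[C@](OC(=O)/C=C/c2ccc3OC(C)(C)Oc3c2)(C(=O)OC(C)(C)C)C[C@H]1OC(=O)/C=C/c1ccc2OC(C)(C)Oc2c1 | intermediate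
16 | succinic anhydride | O=C1CCC(=O)O1 | starting material
17 | tert-butyl 1,3,5-tri-O-Caf*-4-O-(3-carboxypropanoyl)-(−)-quinate | O=C(O)CCC(=O)O[C@H]1[C@H](OC(=O)/C=C/c2ccc3OC(C)(C)Oc3c2)C[C@](OC(=O)/C=C/c2ccc3OC(C)(C)Oc3c2)(C(=O)OC(C)(C)C)C[C@H]1OC(=O)/C=C/c1ccc2OC(C)(C)Oc2c1 | intermediate
18 | 1,3,5-tri-O-caffeoyl-4-O-succinoyl-(−)-quinic acid (CNP0143991.1) | O=C(O)CCC(=O)O[C@H]1[C@H](OC(=O)/C=C/c2ccc(O)c(O)c2)C[C@](OC(=O)/C=C/c2ccc(O)c(O)c2)(C(=O)O)C[C@H]1OC(=O)/C=C/c1ccc(O)c(O)c1 | target

**Totals**
Total step count: 9.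
Longest linear sequence: 8 steps (1, 2, 3, 4, 6, 7, 8, 9; step 5 is a one-step branch from 4).

**Three steps most likely to fail**

Step 6 is the most likely to fail. The radical C–O coupling is untested, and racemic background oxidation, acylation of the amine catalyst by the perester and epimerisation of the α-acyloxy ketone can all erode it. The fallback replaces the radical coupling by an ionic nitroso-aldol sequence and sets out from 10. L-Proline (30 mol%) and nitrosobenzene (3 equiv, slow addition) in DMSO at rt give tert-butyl (3R,5R)-3,5-bis(anilinooxy)-1-(Caf*-oxy)-4-oxocyclohexane-1-carboxylate F1. CuSO4·5H2O (30 mol%) in MeOH at 0 °C cleaves both N–O bonds to tert-butyl (3R,5R)-3,5-dihydroxy-1-(Caf*-oxy)-4-oxocyclohexane-1-carboxylate F2. Acylation of F2 with acid chloride 6 (2.4 equiv, freshly made from 4 as in the first half of step 3; pyridine, CH2Cl2, −20 °C) comes back to the route at 14.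

Step 7 is the next risk. Face selectivity rests only on the chair preference dictated by the remote C1 substituents, and the new alkoxide can trigger acyl migration. The fallback sets out from 14 and replaces reagent control by enzyme control: a ketoreductase panel (NADPH, glucose and glucose dehydrogenase for recycling, pH 6.5 buffer with DMSO, 30 °C) is screened for an enzyme that recognises the whole molecule. It comes back at 15 and makes no new compound (F0).

Step 8 is the third risk. The 4-OH is flanked by two esters, and base or DMAP can move a Caf* group onto O4 before the succinate arrives. The fallback sets out from 15 and changes the acyl donor and the activation. Carbodiimide coupling with 4-tert-butoxy-4-oxobutanoic acid (diisopropylcarbodiimide, 4-(dimethylamino)pyridinium tosylate, CH2Cl2, rt, near neutral) gives tert-butyl 1,3,5-tri-O-Caf*-4-O-(4-tert-butoxy-4-oxobutanoyl)-(−)-quinate F3. The TFA/H2O conditions of step 9 then remove both tert-butyl esters and the three acetonides, and the route is rejoined at 18.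

**Further compounds**
F1 | step 6 | tert-butyl (3R,5R)-3,5-bis(anilinooxy)-1-(Caf*-oxy)-4-oxocyclohexane-1-carboxylate | O=C1[C@H](ONc2ccccc2)CC(OC(=O)/C=C/c2ccc3OC(C)(C)Oc3c2)(C(=O)OC(C)(C)C)C[C@H]1ONc1ccccc1
F2 | step 6 | tert-butyl (3R,5R)-3,5-dihydroxy-1-(Caf*-oxy)-4-oxocyclohexane-1-carboxylate | O=C1[C@H](O)CC(OC(=O)/C=C/c2ccc3OC(C)(C)Oc3c2)(C(=O)OC(C)(C)C)C[C@H]1O
F0 | step 7 | none | none
F3 | step 8 | tert-butyl 1,3,5-tri-O-Caf*-4-O-(4-tert-butoxy-4-oxobutanoyl)-(−)-quinate | CC(C)(C)OC(=O)CCC(=O)O[C@H]1[C@H](OC(=O)/C=C/c2ccc3OC(C)(C)Oc3c2)C[C@](OC(=O)/C=C/c2ccc3OC(C)(C)Oc3c2)(C(=O)OC(C)(C)C)C[C@H]1OC(=O)/C=C/c1ccc2OC(C)(C)Oc2c1
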